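**Strategy.** The cycloheptene (seven-membered ring) of the target is cut on both sides of its C7–C8(CH3) unit (daucane numbering), at C6–C7 and C8–C9. A trans-1,2-disubstituted cyclopentane that already holds C1, C4 and C5, with an aryl ketone arm ending at C6 and an acetaldehyde arm ending at C9, is annulated with isopropenyltriphenylphosphonium bromide. Michael addition of the ketone enolate forms C6–C7, and the ylide so generated closes C8=C9 by intramolecular Wittig reaction. The step exploits the C8–C9 epoxide as a latent trisubstituted alkene and the C6 ester as a latent aroyl ketone; one peracid treatment later delivers both.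

Key step: step 10

Remark 1: daucane numbering is used throughout: C1 (quaternary, CH3), C2, C3, C4 (carbinol, isopropyl) and C5 (ring-fusion CH) in the five-membered ring; C6 (ester carbon), C7, C8 (CH3), C9 and C10 in the seven-membered ring; β is the face of the C1 methyl group.
Remark 2: the sense of induction in step 1 is assumed to be selectable by taking the quinine- or the quinidine-derived amine; the one that gives the (1R,5R) epoxide is used.
Remark 3: 8, 9 and 15 are drawn as open γ-hydroxy ketones; each may sit in equilibrium with its five-membered hemiketal, which does not change the chemistry.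

Step 1
Reactants: 1 3-methylcyclopent-2-en-1-one
Product: 2 (1R,5R)-5-methyl-6-oxabicyclo[3.1.0]hexan-2-one
Conditions: 9-amino-9-deoxy-epi-quinidine (10 mol %), CF3CO2H (20 mol %), 50% aq H2O2, dioxane, 50 °C
Reagents that add atoms: hydrogen peroxide, OO
Why: Iminium-activated Weitz–Scheffer epoxidation of a cyclic enone by a cinchona primary amine salt, in which the chiral amine fixes the face of hydroperoxide attack so that the cis-fused epoxide should form as one enantiomer.

Step 2
Reactants: 2 (1R,5R)-5-methyl-6-oxabicyclo[3.1.0]hexan-2-one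
Product: 3 (1S,2R,5R)-5-methyl-2-(propan-2-yl)-6-oxabicyclo[3.1.0]hexan-2-ol
Conditions: iPrMgCl, CeCl3, THF, −78 °C; aq NH4Cl
Reagents that add atoms: isopropylmagnesium chloride, CC(C)[Mg]Cl
Why: Organocerium 1,2-addition to an α,β-epoxy ketone should occur anti to the epoxide oxygen, which sets the tertiary carbinol C4 as R and leaves the epoxide intact.

Step 3
Reactants: 3 (1S,2R,5R)-5-methyl-2-(propan-2-yl)-6-oxabicyclo[3.1.0]hexan-2-ol
Product: 4 (1R)-3-methyl-1-(propan-2-yl)cyclopent-2-en-1-ol
Conditions: WCl6 (3 equiv), n-BuLi (6 equiv), THF, −78 °C → rt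
Reagents that add atoms: none
Why: Low-valent tungsten deoxygenation of a trisubstituted epoxide regenerates the C5=C1 alkene without touching the carbinol, so the absolute configuration set in steps 1 and 2 is now stored in C4 alone.

Step 4
Reactants: 4 (1R)-3-methyl-1-(propan-2-yl)cyclopent-2-en-1-ol
Product: 5 (1R)-1-(2-bromo-1-ethoxyethoxy)-3-methyl-1-(propan-2-yl)cyclopent-2-ene (both acetal epimers)
Conditions: ethyl vinyl ether, NBS, CH2Cl2, −40 → 0 °C
Reagents that add atoms: ethyl vinyl ether, C=COCC; N-bromosuccinimide, O=C1CCC(=O)N1Br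
Why: Ueno–Stork bromoacetal formation, in which the enol ether out-competes the ring alkene for the bromonium source and the tertiary alcohol traps the oxocarbenium ion; the acetal centre is of no consequence.

Step 5
Reactants: 5 (1R)-1-(2-bromo-1-ethoxyethoxy)-3-methyl-1-(propan-2-yl)cyclopent-2-ene
Product: 6 (3aR,4R,6aR)-2-ethoxy-4-methyl-4-(prop-2-en-1-yl)-6a-(propan-2-yl)hexahydro-2H-cyclopenta[b]furan (both C2 epimers)
Conditions: allyltributylstannane (3 equiv), AIBN (cat.), benzene, 80 °C
Reagents that add atoms: allyltributylstannane, C=CC[Sn](CCCC)(CCCC)CCCC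
Why: Ueno–Stork 5-exo-trig radical cyclisation followed by Keck allylation: the tether can reach C5 only on the face of the C4–O bond (cis-fused ring), and the tertiary C1 radical should be allylated on the convex face anti to the new C5–C6 bond, which sets C5 and the quaternary C1 from C4.

Step 6
Reactants: 6 (3aR,4R,6aR)-2-ethoxy-4-methyl-4-(prop-2-en-1-yl)-6a-(propan-2-yl)hexahydro-2H-cyclopenta[b]furan
Product: 7 (3aR,4R,6aR)-4-methyl-4-(prop-2-en-1-yl)-6a-(propan-2-yl)hexahydro-2H-cyclopenta[b]furan-2-one
Conditions: CrO3, H2SO4, H2O, acetone, 0 °C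
Reagents that add atoms: water, O
Why: Jones oxidation hydrolyses the ethyl acetal and oxidises the lactol to the γ-lactone, so both acetal epimers converge while the terminal alkene and all stereocentres are untouched.

Step 7
Reactants: 7 (3aR,4R,6aR)-4-methyl-4-(prop-2-en-1-yl)-6a-(propan-2-yl)hexahydro-2H-cyclopenta[b]furan-2-one
Product: 8 1-(4-bromophenyl)-2-[(1R,2R,5R)-2-hydroxy-5-methyl-5-(prop-2-en-1-yl)-2-(propan-2-yl)cyclopentyl]ethan-1-one
Conditions: 1,4-dibromobenzene, n-BuLi, THF, −78 °C; then 7, −78 °C; aq NH4Cl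
Reagents that add atoms: 4-bromophenyllithium (from 1,4-dibromobenzene and n-BuLi), [Li]c1ccc(Br)cc1
Why: Mono-addition of an aryllithium to a lactone stops at the tetrahedral lithium hemiketal at −78 °C and releases the aryl ketone and the tertiary C4 hydroxyl on work-up; the bromoarene is chosen because its ketone later migrates correctly in the Baeyer–Villiger step.

Step 8
Reactants: 8 1-(4-bromophenyl)-2-[(1R,2R,5R)-2-hydroxy-5-methyl-5-(prop-2-en-1-yl)-2-(propan-2-yl)cyclopentyl]ethan-1-one
Product: 9 2-[(1R,2R,3R)-2-[2-(4-bromophenyl)-2-oxoethyl]-3-hydroxy-1-methyl-3-(propan-2-yl)cyclopentyl]acetaldehyde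
Conditions: O3, CH2Cl2/MeOH, −78 °C; then Me2S
Reagents that add atoms: ozone, [O-][O+]=O
Why: Ozonolysis with reductive work-up cleaves the only alkene to the C9 aldehyde, the electron-poor bromoarene being inert at −78 °C.

Step 9
Reactants: 10 triphenylphosphine; 11 2-bromopropene
Product: 12 triphenyl(prop-1-en-2-yl)phosphonium bromide
Conditions: Pd(PPh3)4 (2 mol %), toluene, 100 °C, sealed tube
Reagents that add atoms: none
Why: Palladium-catalysed P–C(sp2) coupling (oxidative addition of the alkenyl bromide, then reductive elimination of the phosphonium salt) is an established route to alkenylphosphonium halides.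

Step 10
Reactants: 9 2-[(1R,2R,3R)-2-[2-(4-bromophenyl)-2-oxoethyl]-3-hydroxy-1-methyl-3-(propan-2-yl)cyclopentyl]acetaldehyde; 12 triphenyl(prop-1-en-2-yl)phosphonium bromide
Product: 15 (4-bromophenyl)[(3R,3aR,4S,8aR)-3-hydroxy-6,8a-dimethyl-3-(propan-2-yl)-1,2,3,3a,4,5,8,8a-octahydroazulen-4-yl]methanone, via sodium enolate 13 (not isolated), via phosphorus ylide 14 (not isolated)
Conditions: NaH (1.05 equiv), THF/DMF, 0 °C; then 12, 0 → 60 °C; then DBU (10 mol %), rt
Reagents that add atoms: none
Why: One equivalent of NaH gives, with the C4 hydroxyl as proton shuttle, the aryl-conjugated ketone enolate, whose C6 adds to the CH2 terminus of the isopropenylphosphonium salt (C6–C7), and the ylide so formed at C8 olefinates the C9 aldehyde intramolecularly (C8=C9) with loss of Ph3P=O. This is the conjugate addition–intramolecular Wittig carbocyclisation of vinylphosphonium salts (Schweizer annulation), used here with the α-methyl reagent. The cycloheptene closes by attack of the ylide carbon on the aldehyde carbonyl (7-exo-trig, through the oxaphosphetane), which forces the ring alkene to be cis. The only new stereocentre, C6, is α to the ketone and should equilibrate (DBU) to the isomer with the aroyl group trans to the C5–C4 bond (6α, pseudo-equatorial), while C1, C4 and C5 are untouched. The step needs the ketone and not the aldehyde to act as nucleophile: the benzoyl-type enolate should be the thermodynamic enolate in DMF and its C6 is less hindered than the neopentylic C10, the aldehyde is the only carbonyl the ylide can reach through a seven-membered transition state, and aldol closure between the trans-disposed arms would give a strained trans-bicyclo[3.3.0]octane and is reversible.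

Step 11
Reactants: 15 (4-bromophenyl)[(3R,3aR,4S,8aR)-3-hydroxy-6,8a-dimethyl-3-(propan-2-yl)-1,2,3,3a,4,5,8,8a-octahydroazulen-4-yl]methanone
Product: 17 8α,9α-epoxy-4β-hydroxy-5αH-daucan-6α-yl 4-bromobenzoate, via epoxy ketone 16 (not isolated)
Conditions: (CF3CO)2O, urea·H2O2, Na2HPO4, CH2Cl2, 0 °C → rt
Reagents that add atoms: trifluoroperacetic acid, OOC(=O)C(F)(F)F
Why: Buffered trifluoroperacetic acid should first epoxidise the trisubstituted C8=C9 alkene on the α face (anti to the angular C1 methyl group) and then effect Baeyer–Villiger oxidation of the aryl ketone, in which the secondary C6 migrates in preference to the electron-poor 4-bromophenyl group with retention, so the 6α ester arises from the 6α ketone.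

Step 12
Reactants: 17 8α,9α-epoxy-4β-hydroxy-5αH-daucan-6α-yl 4-bromobenzoate
Product: 19 8α,9α-epoxy-4β-hydroxy-5αH-daucan-6α-yl 4-hydroxybenzoate, via aryl boronate 18 (not isolated)
Conditions: Pd(dppf)Cl2 (5 mol %), B2pin2, KOAc, dioxane, 85 °C; then NaBO3·4H2O, THF/H2O, rt
Reagents that add atoms: sodium perborate, [Na+].[O-]OB=O
Why: Miyaura borylation of the aryl bromide followed by perborate oxidation of the C–B bond turns ArBr into ArOH under conditions that should leave the hindered secondary benzoate, the non-allylic epoxide and the tertiary alcohol alone.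

**Compound list**

1 | 3-methylcyclopent-2-en-1-one | CC1=CC(=O)CC1 | starting material
2 | (1R,5R)-5-methyl-6-oxabicyclo[3.1.0]hexan-2-one (cis-fused epoxy ketone) | O=C1CC[C@@]2(C)O[C@@H]12 | intermediate
3 | (1S,2R,5R)-5-methyl-2-(propan-2-yl)-6-oxabicyclo[3.1.0]hexan-2-ol (hydroxyl cis to the epoxide oxygen) | CC(C)[C@]1(O)CC[C@@]2(C)O[C@@H]12 | intermediate
4 | (1R)-3-methyl-1-(propan-2-yl)cyclopent-2-en-1-ol | CC(C)[C@]1(O)CCC(C)=C1 | intermediate
5 | (1R)-1-(2-bromo-1-ethoxyethoxy)-3-methyl-1-(propan-2-yl)cyclopent-2-ene (both acetal epimers) | CC(C)[C@]1(OC(CBr)OCC)CCC(C)=C1 | intermediate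
6 | (3aR,4R,6aR)-2-ethoxy-4-methyl-4-(prop-2-en-1-yl)-6a-(propan-2-yl)hexahydro-2H-cyclopenta[b]furan (cis-fused; allyl anti to C3; both C2 epimers) | CC(C)[C@]12CC[C@](C)(CC=C)[C@H]1CC(OCC)O2 | intermediate
7 | (3aR,4R,6aR)-4-methyl-4-(prop-2-en-1-yl)-6a-(propan-2-yl)hexahydro-2H-cyclopenta[b]furan-2-one | CC(C)[C@]12CC[C@](C)(CC=C)[C@H]1CC(=O)O2 | intermediate
8 | 1-(4-bromophenyl)-2-[(1R,2R,5R)-2-hydroxy-5-methyl-5-(prop-2-en-1-yl)-2-(propan-2-yl)cyclopentyl]ethan-1-one | CC(C)[C@]1(O)CC[C@](C)(CC=C)[C@H]1CC(=O)c1ccc(Br)cc1 | intermediate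
9 | 2-[(1R,2R,3R)-2-[2-(4-bromophenyl)-2-oxoethyl]-3-hydroxy-1-methyl-3-(propan-2-yl)cyclopentyl]acetaldehyde | CC(C)[C@]1(O)CC[C@](C)(CC=O)[C@H]1CC(=O)c1ccc(Br)cc1 | intermediate
10 | triphenylphosphine | c1ccc(cc1)P(c1ccccc1)c1ccccc1 | starting material
11 | 2-bromopropene | CC(Br)=C | starting material
12 | triphenyl(prop-1-en-2-yl)phosphonium bromide | CC(=C)[P+](c1ccccc1)(c1ccccc1)c1ccccc1.[Br-] | intermediate
13 | sodium enolate of 9 (enolate carbon C6) | CC(C)[C@]1(O)CC[C@](C)(CC=O)[C@H]1C=C([O-])c1ccc(Br)cc1.[Na+] | intermediate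
14 | phosphorus ylide formed by C6 addition of 13 to 12 (C6–C7 made; C6 epimers) | CC(C)[C@]1(O)CC[C@](C)(CC=O)[C@H]1C(CC(C)=P(c1ccccc1)(c1ccccc1)c1ccccc1)C(=O)c1ccc(Br)cc1 | intermediate
15 | (4-bromophenyl)[(3R,3aR,4S,8aR)-3-hydroxy-6,8a-dimethyl-3-(propan-2-yl)-1,2,3,3a,4,5,8,8a-octahydroazulen-4-yl]methanone (6α-aroyl-4β-hydroxydauc-8-ene) | CC(C)[C@]1(O)CC[C@]2(C)CC=C(C)C[C@H](C(=O)c3ccc(Br)cc3)[C@H]21 | intermediate
16 | 8α,9α-epoxide of 15 | CC(C)[C@]1(O)CC[C@]2(C)C[C@@H]3O[C@]3(C)C[C@H](C(=O)c3ccc(Br)cc3)[C@H]21 | intermediate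
17 | 8α,9α-epoxy-4β-hydroxy-5αH-daucan-6α-yl 4-bromobenzoate | CC(C)[C@]1(O)CC[C@]2(C)C[C@@H]3O[C@]3(C)C[C@H](OC(=O)c3ccc(Br)cc3)[C@H]21 | intermediate
18 | 8α,9α-epoxy-4β-hydroxy-5αH-daucan-6α-yl 4-(4,4,5,5-tetramethyl-1,3,2-dioxaborolan-2-yl)benzoate | CC(C)[C@]1(O)CC[C@]2(C)C[C@@H]3O[C@]3(C)C[C@H](OC(=O)c3ccc(cc3)B3OC(C)(C)C(C)(C)O3)[C@H]21 | intermediate
19 | 8α,9α-epoxy-4β-hydroxy-5αH-daucan-6α-yl 4-hydroxybenzoate | CC(C)[C@]1(O)CC[C@]2(C)C[C@@H]3O[C@]3(C)C[C@H](OC(=O)c3ccc(O)cc3)[C@H]21 | target

**Totals.** Total step count: 12. Longest linear sequence: 11 steps (steps 1 to 8 and 10 to 12; step 9 makes the phosphonium salt).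

**Steps most likely to fail**

Step 10. The aldehyde arm may be enolised instead of the ketone, leading to self-condensation or to attack of C10 on the phosphonium salt, and the C4 alkoxide may add through oxygen. The fallback sets out from 8 and comes back at 15. Double deprotonation of 8 with lithium diisopropylamide (alkoxide plus the only possible ketone enolate, no aldehyde being present) and C-alkylation with 3-bromo-2-methylprop-1-ene should give the C6-methallyl ketone F1. Ring-closing metathesis of its allyl and methallyl groups with the second-generation Grubbs catalyst (CH2Cl2, 40 °C) then closes the trisubstituted C8=C9 alkene, and catalytic DBU equilibrates C6 to give 15.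

Step 11. Baeyer–Villiger oxidation of the hindered aryl ketone may be sluggish, may suffer aryl migration, or the new epoxide may open during long exposure to the peracid. The fallback sets out from 15 and comes back at 17. TMSOTf and Et3N give the bis(trimethylsilyl) enol ether F2. Rubottom oxidation with mCPBA (NaHCO3), which also epoxidises C8=C9, followed by fluoride work-up gives the α-hydroxy ketone epoxide F3. Cleavage of the α-ketol with Pb(OAc)4 in methanol gives the C6 ketone F4. Hydroxyl-directed reduction with Me4NBH(OAc)3 (delivery from the 4β-hydroxyl, anti-1,3-diol) gives the 6α-alcohol F5. Acylation of its secondary hydroxyl with 4-bromobenzoyl chloride and DMAP gives 17.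

Step 1. Enantiofacial control or turnover may be insufficient in the amine-catalysed epoxidation of the five-membered enone. The fallback sets out from 1 and comes back at 2. CBS reduction (2-methyl-CBS-oxazaborolidine, BH3·SMe2; the catalyst enantiomer that gives the S alcohol) gives (S)-3-methylcyclopent-2-en-1-ol F6. Hydroxyl-directed epoxidation with VO(acac)2 and t-BuOOH gives the cis-epoxy alcohol F7. Oxidation with Dess–Martin periodinane gives 2.

**Further compounds**

F1 | step 10 | 1-(4-bromophenyl)-2-[(1R,2R,5R)-2-hydroxy-5-methyl-5-(prop-2-en-1-yl)-2-(propan-2-yl)cyclopentyl]-4-methylpent-4-en-1-one (C2 epimers) | CC(C)[C@]1(O)CC[C@](C)(CC=C)[C@H]1C(CC(C)=C)C(=O)c1ccc(Br)cc1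
F2 | step 11 | bis(trimethylsilyl) derivative of 15 (C4 silyl ether and aryl ketone silyl enol ether at C6) | CC(C)[C@]1(O[Si](C)(C)C)CC[C@]2(C)CC=C(C)CC(=C(O[Si](C)(C)C)c3ccc(Br)cc3)[C@H]21
F3 | step 11 | 6-(4-bromobenzoyl)-8α,9α-epoxy-5αH-daucane-4β,6-diol | CC(C)[C@]1(O)CC[C@]2(C)C[C@@H]3O[C@]3(C)CC(O)(C(=O)c3ccc(Br)cc3)[C@H]21
F4 | step 11 | 8α,9α-epoxy-4β-hydroxy-5αH-daucan-6-one | CC(C)[C@]1(O)CC[C@]2(C)C[C@@H]3O[C@]3(C)CC(=O)[C@H]21
F5 | step 11 | 8α,9α-epoxy-5αH-daucane-4β,6α-diol | CC(C)[C@]1(O)CC[C@]2(C)C[C@@H]3O[C@]3(C)C[C@H](O)[C@H]21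
F6 | step 1 | (S)-3-methylcyclopent-2-en-1-ol | O[C@H]1CCC(C)=C1
F7 | step 1 | 5-methyl-6-oxabicyclo[3.1.0]hexan-2-ol with the hydroxyl cis to the epoxide oxygen (alcohol corresponding to 2) | O[C@H]1CC[C@@]2(C)O[C@@H]12
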